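The runs are simulated for an exercise; noise was put on by code.

17.4 % of the starting material charged is the ceiling on target in Monday's flask. Each target takes one reagent, so the reagent charge as a fraction of the starting-material charge, the reagent cap, bounds the target.

| flask | starting material | reagent | protic impurity | free catalyst | remark | time |
|---|---|---|---|---|---|---|
| alder | 0.46 M | 0.322 M | 0.10 M | 2.3 mM | run made earlier |  |
| larch | 0.46 M | 0.322 M | 0.18 M | 2.3 mM | run made earlier |  |
| Thursday's | 0.46 M | 0.322 M | 0.150 M | 0.80 mM |  | 4.0 min |
| Tuesday's | 0.60 M | 0.322 M | 0.150 M | 2.3 mM |  | 4.0 min |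
| Monday's | 0.46 M | 0.0800 M | 0.230 M | 2.3 mM |  | 4.0 min |
| Saturday's | 0.46 M | 0.322 M | 0.230 M | 2.3 mM |  | 4.0 min |
| Wednesday's | 0.46 M | 0.200 M | 0.230 M | 2.3 mM |  | 4.0 min |

| run | time / min | target / % | starting material / % |
|---|---|---|---|
| alder | 0.250 | 13.5 | 31.0 |
| alder | 0.500 | 25.4 | 13.7 |
| alder | 1.33 | 43.4 | 3.6 |
| alder | 3.00 | 49.4 | 0.6 |
| larch | 0.667 | 30.9 | 8.2 |
| larch | 1.33 | 41.4 | 2.9 |
| larch | 2.00 | 45.7 | 1.2 |
| larch | 3.00 | 47.9 | 0.5 |

(scatter of a reading: 0.3 percentage points)

- in percentages every species weighs as the starting material in it: one side product counts as two
- candidate steps: reagent + catalyst intermediate -> free catalyst + target; starting material + open intermediate -> side product; starting material + protic impurity -> quenched substrate; starting material + free catalyst <-> free catalyst + open intermediate; free catalyst + open intermediate <-> catalyst intermediate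
- no earlier run changes the charge of free catalyst; that part of a forecast is a guess

- the flasks by amount of target, in percent of the starting material charged, highest first, at 4.0 min (Thursday's / Tuesday's / Monday's / Saturday's / Wednesday's)
- the amount of target, in percent of the starting material charged of the flask you put first, at 4.0 min
- the amount of target, in percent of the starting material charged of the flask you put last, at 4.0 min

1. Bound from above: Monday's has the lowest cap. A cap is an upper limit for its own flask and does not rank the flasks, so the next steps bracket Monday's target.

2. Bound from below: larch's 47.9 % of target at 3.00 min means that 68.4 % of its reagent is spent. The target step is first order in reagent, so at equal catalyst intermediate the fraction spent does not depend on the reagent charge, and Monday's runs longer. Larch's fraction of Monday's cap gives 11.9 %.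

3. Tighter ceiling: alder's first reading spends reagent at 0.771 min⁻¹, a pseudo-first-order constant. Alder's target rises at a lower pace between its last two readings than over its first, so holding the first pace for 4.0 min is reckoned to overstate Monday's, and the reckoned ceiling is 16.6 %.

4. The forecast, reckoned separately, gives Saturday's > Tuesday's > Wednesday's > Thursday's > Monday's, with 48 % (46.8 % to 49.2 %) for the first flask and 16.5 % (15 % to 17.4 %) for the last: “reagent decay with a time constant near 1.25 min leaves about 16.5%”. Its low value stands inside the bracket.

5. The flasks give Saturday's > Tuesday's > Wednesday's > Thursday's > Monday's, with 47.1 % first and 16.1 % last.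

    reagent + catalyst intermediate → free catalyst + target (k = 27.0 L mol⁻¹ s⁻¹)
    starting material + open intermediate → side product (k = 0.140 L mol⁻¹ s⁻¹)
    starting material + protic impurity → quenched substrate (k = 0.0690 L mol⁻¹ s⁻¹)
    starting material + free catalyst ⇌ free catalyst + open intermediate (K = 2.50, k = 40.0 L mol⁻¹ s⁻¹)
    free catalyst + open intermediate ⇌ catalyst intermediate (K = 3.60 L mol⁻¹, k = 140 L mol⁻¹ s⁻¹)

In Monday's, side product and quenched substrate have half of their turnover up to 4.0 min behind them by 0.303 min and 0.267 min, each shorter than the 1.30 min reagent time read from alder. Monday's reagent stands at 7.3 % of its own charge at 4.0 min, and its target is 92.5 % of the cap. A flask like Monday's with 0.048 M of reagent has a cap of 10.4 %, and its 9.83 % of target is 94.5 % of that cap.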